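**Retrosynthetic overview**

1. Target 17 is the 1β-(E)-p-coumaroyl ester of 5α-hydroxydrim-7-ene-11,12-dial; the last two operations are a cis-1,4-hydrogenation of a ring B 6,8-diene (puts H on C9, leaves C7=C8) and the unmasking of C12 and of the phenol.
2. Key disconnection: ring B is cut at C7–C8 and C9–C10 (Diels–Alder reaction of the ring A vinylcyclohexenyl ester 10 with the C4 ynal 12) and at C5–O (Schenck ene reaction with O2); the three components are joined in one pot.
3. Enabling feature: ring B carries its two formyl carbons on adjacent C8 and C9 beside quaternary C10, and the tertiary C5–OH is homoallylic to C7=C8; a C5=C6/C8=C9 cyclohexa-1,4-diene whose only allylic hydrogens sit on C7 maps onto this exactly (ynal as the C8–C9 unit, O2 ene reaction at C5).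
4. Ring order: ring A first (bought as a cyclohexenone; gem-dimethyl group, vinyl group, C1 carbinol by CBS reduction, ester attached), ring B second in the key step; stereocontrol is relayed C1 → C10 → C5 and C9.

Key step: step 7

Remark on the chemistry: bicyclic compounds are numbered as drimanes (ring A = C1–C5 and C10, ring B = C5–C10, C11 on C9, C12 on C8, methyl groups on C4 and C10), β is the face of the C10 methyl group, and the cycloaddition is assumed to give mainly the regioisomer with the free formyl group on C9.

**Route**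

Step 1
Reactants: 1 3-ethoxy-2-methylcyclohex-2-en-1-one
Product: 3 3-ethoxy-2,6,6-trimethylcyclohex-2-en-1-one, via monomethyl enone 2 (not isolated)
Conditions: LiN(iPr)2 (LDA, 1.1 equiv), THF, −78 °C, then MeI, −78 → 0 °C; recool, LiN(iPr)2 (1.2 equiv), −78 °C, then MeI, −78 °C → rt
Reagents that add atoms: iodomethane, CI
Why: Kinetic α′-deprotonation of the vinylogous ester (Stork–Danheiser alkylation) is regiospecific for C6, so both methyl groups of the future C4 gem-dimethyl unit go onto one carbon and no stereocenter survives.

Step 2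
Reactants: 3 3-ethoxy-2,6,6-trimethylcyclohex-2-en-1-one
Product: 5 2,4,4-trimethyl-3-vinylcyclohex-2-en-1-one, via tertiary allylic alcohol 4 (not isolated)
Conditions: CH2=CHMgBr (1.5 equiv), THF, 0 °C → rt; then 1 M aq. HCl, rt
Reagents that add atoms: vinylmagnesium bromide, C=C[Mg]Br; water, O
Why: Stork–Danheiser transposition, in which the Grignard reagent adds 1,2 to the only carbonyl group and aqueous acid hydrolyses the enol ether with loss of the tertiary hydroxyl group, should give the 3-vinyl enone that holds the C10=C5–C6=C7 diene carbons without forming a stereocenter.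

Step 3
Reactants: 5 2,4,4-trimethyl-3-vinylcyclohex-2-en-1-one
Product: 6 (R)-2,4,4-trimethyl-3-vinylcyclohex-2-en-1-ol
Conditions: (S)-2-methyl-CBS-oxazaborolidine (0.2 equiv), catecholborane (1.5 equiv), toluene, −78 °C; aq. NaOH work-up
Reagents that add atoms: none
Why: Corey–Bakshi–Shibata reduction, in which the α-methylated alkene arm acts as the large substituent, so that the (S)-catalyst should deliver hydride to the face that gives the (R)-carbinol (the future 1β-oxygen), while catecholborane at −78 °C leaves the diene alone.

Step 4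
Reactants: 7 (E)-p-coumaric acid
Product: 9 (E)-3-[4-(tert-butyldimethylsilyloxy)phenyl]prop-2-enoic acid, via silyl ester 8 (not isolated)
Conditions: TBSCl (2.3 equiv), imidazole (5 equiv), DMF, rt; then AcOH/THF/H2O (3:1:1), rt
Reagents that add atoms: tert-butyldimethylsilyl chloride, CC(C)(C)[Si](C)(C)Cl
Why: Exhaustive silylation followed by selective hydrolysis of the far more labile silyl ester (a protection step) should free the acid and keep the phenol masked, the E alkene being untouched.

Step 5
Reactants: 6 (R)-2,4,4-trimethyl-3-vinylcyclohex-2-en-1-ol; 9 (E)-3-[4-(tert-butyldimethylsilyloxy)phenyl]prop-2-enoic acid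
Product: 10 (R)-2,4,4-trimethyl-3-vinylcyclohex-2-en-1-yl (E)-3-[4-(tert-butyldimethylsilyloxy)phenyl]prop-2-enoate
Conditions: DCC (1.3 equiv), DMAP (0.2 equiv), CH2Cl2, 0 °C → rt
Reagents that add atoms: none
Why: Steglich esterification acylates the oxygen of the allylic alcohol, so the C1 configuration is retained and the complete ester side chain is in place before ring B is built.

Step 6
Reactants: 11 3,3-diethoxyprop-1-yne
Product: 12 4,4-diethoxybut-2-ynal
Conditions: n-BuLi (1.05 equiv), THF, −78 °C; DMF (2 equiv), −78 → 0 °C; poured into cold 10% aq. KH2PO4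
Reagents that add atoms: N,N-dimethylformamide, CN(C)C=O
Why: Formylation of the lithium acetylide with DMF, with an inverse phosphate quench that keeps the liberated dimethylamine from adding to the ynal, should give the C4 unit with one free and one masked formyl group and no stereocenter.

Step 7
Reactants: 10 (R)-2,4,4-trimethyl-3-vinylcyclohex-2-en-1-yl (E)-3-[4-(tert-butyldimethylsilyloxy)phenyl]prop-2-enoate; 12 4,4-diethoxybut-2-ynal
Product: 15 (1R,5R,10S)-1β-[(E)-4-(tert-butyldimethylsilyloxy)cinnamoyloxy]-12,12-diethoxy-5α-hydroxydrima-6,8-dien-11-al, via cycloadduct 13 (not isolated), via hydroperoxide 14 (not isolated)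
Conditions: 10 (1 equiv), 12 (1.5 equiv), toluene, 90 °C, sealed tube, argon; evaporate volatiles; CH2Cl2, meso-tetraphenylporphyrin (1 mol%), O2, visible light, −20 °C; then PPh3 (1.5 equiv), −20 °C → rt
Reagents that add atoms: dioxygen, O=O
Why: Heating 10 with 12 effects a thermal, concerted [4+2] cycloaddition of the C10=C5–C6=C7 diene with the C8≡C9 alkyne, which closes ring B by forming C7–C8 and C9–C10 in one suprafacial event (intermolecular Diels–Alder annulation onto ring A; closest known type: addition of acetylenic dienophiles to 2,6,6-trimethyl-1-vinylcyclohexenes) and gives the skipped diene 13. Singlet oxygen then adds to C5 of the electron-rich C5=C6 bond with transfer of the 7α-hydrogen (Schenck ene reaction, the same pattern as the 5α-hydroperoxidation of 5-ene steroids), and PPh3 reduces the O–O bond of 14 to the alcohol 15. The quaternary C10 is controlled by C1: its acyloxy group sits pseudoaxial to avoid strain with the C10 methyl group and screens the β face, so C9 bonds from the α face and the methyl group ends cis to the C1 oxygen. C5 is controlled by the C10 methyl group and the axial C4 methyl group, which both close the β face, so oxygen enters α, trans to the C10 methyl group. The cycloaddition needs the formyl-bearing alkyne carbon to bond to C10: the larger HOMO coefficient and the lower hindrance at C7 pair that terminus with the acetal-bearing β-carbon of the ynal, and the minor regioisomer would converge on 17 through steps 8 and 9 in any case. The oxygenation needs chemo- and regioselectivity: C7 carries the only allylic hydrogens of C5=C6, the tetrasubstituted C8=C9 enal and the cinnamate are too electron-poor for singlet oxygen, and the quaternary C10 forbids aromatisation of the cyclohexadiene.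

Step 8
Reactants: 15 (1R,5R,10S)-1β-[(E)-4-(tert-butyldimethylsilyloxy)cinnamoyloxy]-12,12-diethoxy-5α-hydroxydrima-6,8-dien-11-al
Product: 16 (1R,5R,9R,10S)-1β-[(E)-4-(tert-butyldimethylsilyloxy)cinnamoyloxy]-12,12-diethoxy-5α-hydroxydrim-7-en-11-al
Conditions: (naphthalene)Cr(CO)3 (0.2 equiv), H2 (70 atm), THF, 45 °C
Reagents that add atoms: none
Why: Cr(CO)3-catalysed cis-1,4-hydrogenation of a conjugated diene held s-cis in ring B (the reaction type that turns sorbates into (Z)-3-hexenoates) should bind the metal on the α face, which is open and carries the C5 hydroxyl group while β is shielded by the C10 methyl group, and deliver both hydrogens there, so that C9 gains Hα (formyl group β), the double bond settles at C7=C8 and the isolated cinnamate alkene is left.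

Step 9
Reactants: 16 (1R,5R,9R,10S)-1β-[(E)-4-(tert-butyldimethylsilyloxy)cinnamoyloxy]-12,12-diethoxy-5α-hydroxydrim-7-en-11-al
Product: 17 (1R,5R,9R,10S)-1β-[(E)-4-hydroxycinnamoyloxy]-5α-hydroxydrim-7-ene-11,12-dial (CNP0323926.1)
Conditions: HF·pyridine, THF/H2O (10:1), 0 °C → rt; pH 7 phosphate buffer work-up
Reagents that add atoms: water, O
Why: Aqueous acid should hydrolyse the allylic diethyl acetal through the C7=C8-stabilised oxocarbenium ion while HF removes the aryl silyl group, and since no base is present the C9 stereocenter next to the C11 aldehyde should hold and the new C12 enal makes C7=C8 the conjugated position.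

**Compound list**

1 | 3-ethoxy-2-methylcyclohex-2-en-1-one | CCOC1=C(C)C(=O)CCC1 | starting material
2 | 3-ethoxy-2,6-dimethylcyclohex-2-en-1-one (racemic, formed in the flask) | CCOC1=C(C)C(=O)C(C)CC1 | intermediate
3 | 3-ethoxy-2,6,6-trimethylcyclohex-2-en-1-one | CCOC1=C(C)C(=O)C(C)(C)CC1 | intermediate
4 | 3-ethoxy-2,6,6-trimethyl-1-vinylcyclohex-2-en-1-ol (racemic, present as its magnesium alkoxide, formed in the flask) | CCOC1=C(C)C(O)(C=C)C(C)(C)CC1 | intermediate
5 | 2,4,4-trimethyl-3-vinylcyclohex-2-en-1-one | C=CC1=C(C)C(=O)CCC1(C)C | intermediate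
6 | (R)-2,4,4-trimethyl-3-vinylcyclohex-2-en-1-ol | C=CC1=C(C)[C@H](O)CCC1(C)C | intermediate
7 | (E)-p-coumaric acid | OC(=O)/C=C/c1ccc(O)cc1 | starting material
8 | tert-butyldimethylsilyl (E)-3-[4-(tert-butyldimethylsilyloxy)phenyl]prop-2-enoate (formed in the flask) | CC(C)(C)[Si](C)(C)OC(=O)/C=C/c1ccc(O[Si](C)(C)C(C)(C)C)cc1 | intermediate
9 | (E)-3-[4-(tert-butyldimethylsilyloxy)phenyl]prop-2-enoic acid | CC(C)(C)[Si](C)(C)Oc1ccc(/C=C/C(=O)O)cc1 | intermediate
10 | (R)-2,4,4-trimethyl-3-vinylcyclohex-2-en-1-yl (E)-3-[4-(tert-butyldimethylsilyloxy)phenyl]prop-2-enoate | C=CC1=C(C)[C@H](OC(=O)/C=C/c2ccc(O[Si](C)(C)C(C)(C)C)cc2)CCC1(C)C | intermediate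
11 | 3,3-diethoxyprop-1-yne | C#CC(OCC)OCC | starting material
12 | 4,4-diethoxybut-2-ynal | O=CC#CC(OCC)OCC | intermediate
13 | (1R,10S)-1β-[(E)-4-(tert-butyldimethylsilyloxy)cinnamoyloxy]-12,12-diethoxydrima-5,8-dien-11-al (10β-methyl; formed in the flask) | CC1(C)CC[C@@H](OC(=O)/C=C/c3ccc(O[Si](C)(C)C(C)(C)C)cc3)[C@]2(C)C(C=O)=C(C(OCC)OCC)CC=C12 | intermediate
14 | (1R,5R,10S)-1β-[(E)-4-(tert-butyldimethylsilyloxy)cinnamoyloxy]-12,12-diethoxy-5α-hydroperoxydrima-6,8-dien-11-al (formed in the flask) | CC1(C)CC[C@@H](OC(=O)/C=C/c3ccc(O[Si](C)(C)C(C)(C)C)cc3)[C@]2(C)C(C=O)=C(C(OCC)OCC)C=C[C@@]12OO | intermediate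
15 | (1R,5R,10S)-1β-[(E)-4-(tert-butyldimethylsilyloxy)cinnamoyloxy]-12,12-diethoxy-5α-hydroxydrima-6,8-dien-11-al | CC1(C)CC[C@@H](OC(=O)/C=C/c3ccc(O[Si](C)(C)C(C)(C)C)cc3)[C@]2(C)C(C=O)=C(C(OCC)OCC)C=C[C@@]12O | intermediate
16 | (1R,5R,9R,10S)-1β-[(E)-4-(tert-butyldimethylsilyloxy)cinnamoyloxy]-12,12-diethoxy-5α-hydroxydrim-7-en-11-al (9α-H, 11-formyl group β) | CC1(C)CC[C@@H](OC(=O)/C=C/c3ccc(O[Si](C)(C)C(C)(C)C)cc3)[C@]2(C)[C@@H](C=O)C(C(OCC)OCC)=CC[C@@]12O | intermediate
17 | (1R,5R,9R,10S)-1β-[(E)-4-hydroxycinnamoyloxy]-5α-hydroxydrim-7-ene-11,12-dial (CNP0323926.1) | CC1(C)CC[C@@H](OC(=O)/C=C/c2ccc(O)cc2)[C@]2(C)[C@@H](C=O)C(C=O)=CC[C@@]12O | target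

**Count and risks**

Total step count: 9. Longest linear sequence: 7 steps (steps 1, 2, 3, 5, 7, 8, 9); steps 4 and 6 are side branches.

Steps most likely to fail:

Step 7. The photo-oxygenation stage may be eroded by over-oxidation (competing [4+2] addition of singlet oxygen to the cyclohexa-1,3-diene that the ene reaction creates) or by incomplete face control at C5. In that case the thermal stage would be run alone from 10 and 12 and the cycloadduct 13 isolated. Epoxidation of its electron-rich C5=C6 bond with m-chloroperoxybenzoic acid (NaHCO3, CH2Cl2, 0 °C) should give, from the α face, the 5α,6α-epoxy-8-en-11-al F1. DBU (CH2Cl2, 0 °C → rt) should then remove a C7 hydrogen (γ to the C11 aldehyde) and open the oxirane by vinylogous β-elimination, which comes back to the route at 15.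

Step 8. The hydrogenation may suffer from catalyst deactivation (transfer of the Cr(CO)3 fragment to the aryl ring of the ester) or from competing 1,4-reduction of the C8=C9–C11=O enal. In that case the two hydrogens would be introduced in two separate events starting from 15. Hydroxyl-directed hydrogenation of C6=C7 with [Ir(cod)(PCy3)(py)]PF6 and H2 (1 atm, CH2Cl2, 0 °C) should give the 6,7-dihydro 8-en-11-al F2. KN(SiMe3)2 (2.5 equiv, THF, −78 °C) followed by a kinetic quench with AcOH should then deconjugate it through the extended enolate, protonating C9 from the α face; this returns to the route at 16.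

Step 9. The unmasking may fail through acid-catalysed migration of the C7=C8 bond back into conjugation with the C11 aldehyde before the acetal has gone, through epimerisation at C9, or through dehydration of the tertiary alcohol. In that case the order of the last two operations would be reversed. Compound 15, which has no stereocenter at C9 and nothing to isomerise, would be unmasked first (HF·pyridine, THF/H2O) to the free phenol 6,8-diene-11,12-dial F3. The 1,4-hydrogenation with (naphthalene)Cr(CO)3 and H2 would then be the last step, run under neutral conditions, and would come back to the route at the target 17.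

Further compounds
F1 | step 7 | 1β-[(E)-4-(tert-butyldimethylsilyloxy)cinnamoyloxy]-12,12-diethoxy-5α,6α-epoxydrim-8-en-11-al | CC1(C)CC[C@@H](OC(=O)/C=C/c4ccc(O[Si](C)(C)C(C)(C)C)cc4)[C@]2(C)C(C=O)=C(C(OCC)OCC)C[C@@H]3O[C@]123
F2 | step 8 | 1β-[(E)-4-(tert-butyldimethylsilyloxy)cinnamoyloxy]-12,12-diethoxy-5α-hydroxydrim-8-en-11-al | CC1(C)CC[C@@H](OC(=O)/C=C/c3ccc(O[Si](C)(C)C(C)(C)C)cc3)[C@]2(C)C(C=O)=C(C(OCC)OCC)CC[C@@]12O
F3 | step 9 | 1β-[(E)-4-hydroxycinnamoyloxy]-5α-hydroxydrima-6,8-diene-11,12-dial | CC1(C)CC[C@@H](OC(=O)/C=C/c3ccc(O)cc3)[C@]2(C)C(C=O)=C(C=O)C=C[C@@]12O
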